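## Retrosynthetic overview

1. Target 12, read as 4-bromo-2-[(1R,2R,3E)-3-(bromomethylidene)-1,2-dimethylcyclopentyl]-5-methylphenol (secondary methyl cis to aryl), comes from its methyl ether 11, and 11 from ketone 10 by an E-selective Wittig bromomethylenation.
2. Ketone 10 comes from 1,3-diol 9 by an acid-triggered 1,2-aryl shift followed by a 1,2-hydride shift. The aryl group moves onto the methyl-bearing carbinol carbon, and the secondary carbinol centre together with the aryl-bearing carbon sets both stereocentres.
3. Diol 9 comes from the prochiral 2-aryl-2-methylcyclopentane-1,3-dione 7 by CBS desymmetrisation and MeMgBr addition.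
4. Dione 7 comes from oxidative ortho C–C coupling of 4-bromo-3-methylphenol 2 with 2-methylcyclopentane-1,3-dione 3. The bromine, put on m-cresol 1 first, blocks the para position and is the aryl bromide of the target.
5. Ring order: the benzene ring (from 1) and the cyclopentane ring (from 3) are bought. No further ring is built; a hemiketal furan ring forms in step 2 and is opened again in step 3.

## Route

Step 1
Reactants: 1 3-methylphenol (m-cresol)
Product: 2 4-bromo-3-methylphenol
Conditions: NBS (1.0 equiv), MeCN, −10 to 0 °C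
Reagents that add atoms: N-bromosuccinimide, O=C1CCC(=O)N1Br
Why: Electrophilic aromatic bromination; the hydroxyl group directs para, so the 4-bromo isomer dominates and the minor 6-bromo isomer is removed by crystallisation.

Step 2
Reactants: 2 4-bromo-3-methylphenol; 3 2-methylcyclopentane-1,3-dione
Product: 5 cis-7-bromo-3a-hydroxy-6,8b-dimethyl-2,3,3a,8b-tetrahydro-1H-cyclopenta[b][1]benzofuran-1-one (racemic hemiketal), via open-chain aryl dione 4 (not isolated)
Conditions: FeCl3 (10 mol %), 1,10-phenanthroline (5 mol %), t-BuOOt-Bu (2 equiv), 3 (2 equiv), (CF3)2CHOH, 50 °C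
Reagents that add atoms: none
Why: Iron-catalysed cross-dehydrogenative coupling of a phenol with a 2-substituted 1,3-dicarbonyl; para is blocked by bromine and the other ortho position is flanked by methyl, so the bond forms at C6, and because the new quaternary carbon cannot enolise the neutral hydroxy dione closes to the hemiketal.

Step 3
Reactants: 5 cis-7-bromo-3a-hydroxy-6,8b-dimethyl-2,3,3a,8b-tetrahydro-1H-cyclopenta[b][1]benzofuran-1-one
Product: 7 2-(5-bromo-2-methoxy-4-methylphenyl)-2-methylcyclopentane-1,3-dione, via ring-opened potassium phenoxide 6 (not isolated)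
Conditions: MeI (1.5 equiv), K2CO3 (2 equiv), DMF, 20 °C
Reagents that add atoms: iodomethane, CI
Why: Williamson ether synthesis; carbonate opens the hemiketal to the more stable phenoxide salt, which is O-methylated, and this unmasks the achiral dione with two enantiotopic carbonyl groups.

Step 4
Reactants: 7 2-(5-bromo-2-methoxy-4-methylphenyl)-2-methylcyclopentane-1,3-dione
Product: 8 (2S,3S)-2-(5-bromo-2-methoxy-4-methylphenyl)-3-hydroxy-2-methylcyclopentan-1-one
Conditions: (R)-2-methyl-CBS-oxazaborolidine [(R)-1-methyl-3,3-diphenyltetrahydro-1H,3H-pyrrolo[1,2-c][1,3,2]oxazaborole] (20 mol %), catecholborane (1.3 equiv), toluene, −60 °C; then MeOH, pH 7 phosphate buffer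
Reagents that add atoms: none
Why: Corey–Bakshi–Shibata reduction used as a desymmetrisation; the (R)-catalyst gives the 3S carbinol (quaternary carbon as the large group), and only the carbonyl that can take hydride anti to the aryl group reacts fast, so the hydroxyl ends cis to aryl and the quaternary carbon becomes 2S, while the neutral work-up avoids retro-aldol opening of the β-hydroxy ketone.

Step 5
Reactants: 8 (2S,3S)-2-(5-bromo-2-methoxy-4-methylphenyl)-3-hydroxy-2-methylcyclopentan-1-one
Product: 9 (1R,2S,3S)-2-(5-bromo-2-methoxy-4-methylphenyl)-1,2-dimethylcyclopentane-1,3-diol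
Conditions: MeMgBr (3.5 equiv), THF, −40 to 0 °C; then aq. NH4Cl
Reagents that add atoms: methylmagnesium bromide, C[Mg]Br
Why: Grignard 1,2-addition to the remaining ketone after deprotonation of the hydroxyl group; methyl is expected anti to the aryl group (1R), but this centre is ionised in step 6, so either epimer serves.

Step 6
Reactants: 9 (1R,2S,3S)-2-(5-bromo-2-methoxy-4-methylphenyl)-1,2-dimethylcyclopentane-1,3-diol
Product: 10 (2R,3R)-3-(5-bromo-2-methoxy-4-methylphenyl)-2,3-dimethylcyclopentan-1-one
Conditions: TfOH (10 mol %), (CF3)2CHOH/CH2Cl2 (1:4), 0.02 M, −20 °C, 30 min; then Et3N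
Reagents that add atoms: none
Why: Proposed new method: a relay semipinacol rearrangement of a 2-aryl-1,3-diol, in which the acid ionises only the tertiary C1 alcohol, the electron-rich aryl group on C2 (exocyclic and aligned with the empty orbital, unlike the ring bonds, which disfavours ring contraction and Grob fragmentation) migrates suprafacially to C1 through a phenonium-type bridged transition structure, and the C3–H bond that lies anti to the departing aryl group then shifts to C2 with push from the C3 oxygen to give the ketone irreversibly, so the quaternary centre forms with full chirality transfer from the aryl-bearing carbon (3R) and the new C2–H ends trans to aryl (secondary methyl cis to aryl, 2R); the closest known reaction types are the semipinacol rearrangement with 1,2-aryl (phenonium) shift and the Meinwald-type 1,2-hydride shift of β-hydroxy carbocations, which have not been coupled on 2-aryl-1,3-diols.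

Step 7
Reactants: 10 (2R,3R)-3-(5-bromo-2-methoxy-4-methylphenyl)-2,3-dimethylcyclopentan-1-one
Product: 11 1-bromo-5-[(1R,2R,3E)-3-(bromomethylidene)-1,2-dimethylcyclopentyl]-4-methoxy-2-methylbenzene
Conditions: Ph3P+CH2Br Br− (3 equiv), KOtBu (2.8 equiv), THF, −78 °C, 1 h; then 10, −78 to 0 °C
Reagents that add atoms: (bromomethyl)triphenylphosphonium bromide, BrC[P+](c1ccccc1)(c1ccccc1)c1ccccc1.[Br-]
Why: Wittig bromomethylenation; bromine turns away from the methyl-bearing C2 and towards the CH2 side, which gives the E isomer as the major product (the minor Z isomer is separated), and ylide made and used cold limits enolisation at C2.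

Step 8
Reactants: 11 1-bromo-5-[(1R,2R,3E)-3-(bromomethylidene)-1,2-dimethylcyclopentyl]-4-methoxy-2-methylbenzene
Product: 12 4-bromo-2-[(1R,2R,3E)-3-(bromomethylidene)-1,2-dimethylcyclopentyl]-5-methylphenol
Conditions: BBr3 (3 equiv), CH2Cl2, −78 to −10 °C; cold aq. NaHCO3 quench
Reagents that add atoms: none
Why: Lewis-acid cleavage of the aryl methyl ether (demethylation); the vinyl bromide is a deactivated alkene and both stereocentres are untouched at low temperature.

## Compound list

1 | 3-methylphenol (m-cresol) | Cc1cccc(O)c1 | starting material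
2 | 4-bromo-3-methylphenol | Cc1cc(O)ccc1Br | intermediate
3 | 2-methylcyclopentane-1,3-dione | CC1C(=O)CCC1=O | starting material
4 | 2-(5-bromo-2-hydroxy-4-methylphenyl)-2-methylcyclopentane-1,3-dione (open-chain aryl dione, achiral, not isolated) | CC1(C(=O)CCC1=O)c1cc(Br)c(C)cc1O | intermediate
5 | cis-7-bromo-3a-hydroxy-6,8b-dimethyl-2,3,3a,8b-tetrahydro-1H-cyclopenta[b][1]benzofuran-1-one (racemic; one enantiomer drawn) | C[C@]12C(=O)CC[C@@]1(O)Oc1cc(C)c(Br)cc12 | intermediate
6 | potassium 4-bromo-5-methyl-2-(1-methyl-2,5-dioxocyclopentyl)phenolate (ring-opened potassium phenoxide, achiral, not isolated) | CC1(C(=O)CCC1=O)c1cc(Br)c(C)cc1[O-].[K+] | intermediate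
7 | 2-(5-bromo-2-methoxy-4-methylphenyl)-2-methylcyclopentane-1,3-dione (achiral) | COc1cc(C)c(Br)cc1C1(C)C(=O)CCC1=O | intermediate
8 | (2S,3S)-2-(5-bromo-2-methoxy-4-methylphenyl)-3-hydroxy-2-methylcyclopentan-1-one | COc1cc(C)c(Br)cc1[C@]1(C)C(=O)CC[C@@H]1O | intermediate
9 | (1R,2S,3S)-2-(5-bromo-2-methoxy-4-methylphenyl)-1,2-dimethylcyclopentane-1,3-diol | COc1cc(C)c(Br)cc1[C@]1(C)[C@](C)(O)CC[C@@H]1O | intermediate
10 | (2R,3R)-3-(5-bromo-2-methoxy-4-methylphenyl)-2,3-dimethylcyclopentan-1-one | COc1cc(C)c(Br)cc1[C@]1(C)CCC(=O)[C@@H]1C | intermediate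
11 | 1-bromo-5-[(1R,2R,3E)-3-(bromomethylidene)-1,2-dimethylcyclopentyl]-4-methoxy-2-methylbenzene | COc1cc(C)c(Br)cc1[C@]1(C)CC/C(=C\Br)[C@@H]1C | intermediate
12 | 4-bromo-2-[(1R,2R,3E)-3-(bromomethylidene)-1,2-dimethylcyclopentyl]-5-methylphenol | Cc1cc(O)c([C@]2(C)CC/C(=C\Br)[C@@H]2C)cc1Br | target

## Step count and risks

Total steps: 8. Longest linear sequence: 8 (1 to 12; 3 enters at step 2).

The three steps most likely to fail:

**Step 2 (oxidative phenol–dione coupling).** The bromophenol is less electron-rich than typical substrates, and homocoupling or dehydration of the hemiketal may compete. The fallback sets out from 2 and comes back at 7. Acetylation of 2 (AcCl, Et3N) gives 4-bromo-3-methylphenyl acetate F1. Fries rearrangement (AlCl3, neat, 140 °C; para is blocked) gives 1-(5-bromo-2-hydroxy-4-methylphenyl)ethan-1-one F2. O-Methylation (MeI, K2CO3) gives 1-(5-bromo-2-methoxy-4-methylphenyl)ethan-1-one F3. Geminal acylation with 1,2-bis(trimethylsilyloxy)cyclobutene and BF3·OEt2 (Mukaiyama aldol) gives 2-[1-(5-bromo-2-methoxy-4-methylphenyl)-1-hydroxyethyl]-2-[(trimethylsilyl)oxy]cyclobutan-1-one F4. CF3CO2H then ring-expands F4 by a pinacol-type 1,2-acyl shift to dione 7.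

**Step 6 (the proposed aryl-shift/hydride-shift relay).** Risks are methyl instead of aryl migration, capture of the cation by the methoxy oxygen, Grob fragmentation of the 1,3-diol to an open-chain alkenyl aldehyde, and acid epimerisation of 10 at C2. The fallback uses known chemistry, sets out from 2 and comes back at 10. Commercial 2,3-dimethylcyclopent-2-en-1-one is reduced with (S)-2-methyl-CBS-oxazaborolidine and BH3·SMe2 to (R)-2,3-dimethylcyclopent-2-en-1-ol F5. Mitsunobu coupling with 2 (PPh3, DIAD, inversion) gives 1-bromo-4-{[(1S)-2,3-dimethylcyclopent-2-en-1-yl]oxy}-2-methylbenzene F6. Thermal aromatic Claisen rearrangement (N,N-diethylaniline, 190 °C) transfers the chirality suprafacially and gives 4-bromo-2-[(1R)-1,2-dimethylcyclopent-2-en-1-yl]-5-methylphenol F7. O-Methylation (MeI, K2CO3) gives 1-bromo-5-[(1R)-1,2-dimethylcyclopent-2-en-1-yl]-4-methoxy-2-methylbenzene F8. Hydroboration–oxidation anti to the aryl group (BH3·THF; NaOH, H2O2) gives (1R,2R,3R)-3-(5-bromo-2-methoxy-4-methylphenyl)-2,3-dimethylcyclopentan-1-ol F9. Dess–Martin oxidation of F9 gives ketone 10.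

**Step 7 (Wittig bromomethylenation).** The ketone is hindered, so the basic ylide may enolise it; the cis aryl/methyl arrangement is the less stable one, so this would epimerise C2. The E/Z ratio may also be modest. The fallback sets out from 10 and comes back at 11. Non-basic methylenation (Zn, CH2Br2, TiCl4) gives 1-bromo-5-[(1R,2S)-1,2-dimethyl-3-methylidenecyclopentyl]-4-methoxy-2-methylbenzene F10. Cross-metathesis with vinylboronic acid pinacol ester (second-generation Hoveyda–Grubbs catalyst) puts boron on the less hindered side and gives 2-{(E)-[(2S,3R)-3-(5-bromo-2-methoxy-4-methylphenyl)-2,3-dimethylcyclopentylidene]methyl}-4,4,5,5-tetramethyl-1,3,2-dioxaborolane F11. Bromodeboronation of F11 with CuBr2 (MeOH/H2O, 80 °C, retention) gives 11.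

Further compounds

F1 | step 2 | 4-bromo-3-methylphenyl acetate | CC(=O)Oc1ccc(Br)c(C)c1
F2 | step 2 | 1-(5-bromo-2-hydroxy-4-methylphenyl)ethan-1-one | CC(=O)c1cc(Br)c(C)cc1O
F3 | step 2 | 1-(5-bromo-2-methoxy-4-methylphenyl)ethan-1-one | COc1cc(C)c(Br)cc1C(C)=O
F4 | step 2 | 2-[1-(5-bromo-2-methoxy-4-methylphenyl)-1-hydroxyethyl]-2-[(trimethylsilyl)oxy]cyclobutan-1-one (mixture of diastereomers) | COc1cc(C)c(Br)cc1C(C)(O)C1(O[Si](C)(C)C)CCC1=O
F5 | step 6 | (R)-2,3-dimethylcyclopent-2-en-1-ol | CC1=C(C)[C@H](O)CC1
F6 | step 6 | 1-bromo-4-{[(1S)-2,3-dimethylcyclopent-2-en-1-yl]oxy}-2-methylbenzene | CC1=C(C)[C@@H](Oc2ccc(Br)c(C)c2)CC1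
F7 | step 6 | 4-bromo-2-[(1R)-1,2-dimethylcyclopent-2-en-1-yl]-5-methylphenol | Cc1cc(O)c([C@]2(C)CCC=C2C)cc1Br
F8 | step 6 | 1-bromo-5-[(1R)-1,2-dimethylcyclopent-2-en-1-yl]-4-methoxy-2-methylbenzene | COc1cc(C)c(Br)cc1[C@]1(C)CCC=C1C
F9 | step 6 | (1R,2R,3R)-3-(5-bromo-2-methoxy-4-methylphenyl)-2,3-dimethylcyclopentan-1-ol | COc1cc(C)c(Br)cc1[C@]1(C)CC[C@@H](O)[C@@H]1C
F10 | step 7 | 1-bromo-5-[(1R,2S)-1,2-dimethyl-3-methylidenecyclopentyl]-4-methoxy-2-methylbenzene | COc1cc(C)c(Br)cc1[C@]1(C)CCC(=C)[C@@H]1C
F11 | step 7 | 2-{(E)-[(2S,3R)-3-(5-bromo-2-methoxy-4-methylphenyl)-2,3-dimethylcyclopentylidene]methyl}-4,4,5,5-tetramethyl-1,3,2-dioxaborolane | COc1cc(C)c(Br)cc1[C@]1(C)CC/C(=C\B2OC(C)(C)C(C)(C)O2)[C@@H]1C
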